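**Plan**

1. Retrosynthesis: first the three C6–O ester bonds to the bicyclic amino alcohol are cut (each is made by Mitsunobu inversion of the C6-epimeric alcohol 10). Then the cyclobutane bonds C1–C2 and C3–C4 are cut: a head-to-tail [2+2] union of a feruloyl C=C (C2=C3) with the 2-methylalk-2-enoate C=C (C4=C1) of a C10 diester.
2. Enabling feature: ring carbon C2 carries the 4-hydroxy-3-methoxyphenyl ring beside the acyl carbon C3, so before closure aryl–C2=C3–C=O is a cinnamoyl chromophore whose triplet keeps a benzylic radical at C2. C1 carries methyl and ester and becomes a tertiary α-ester radical, so the most stabilised 1,4-biradical closes to the 1,3-dicarboxylate ring with every vicinal pair trans.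
3. Forward order: the cyclopentanone and piperidine rings of the amino alcohol arise together in a Pauson–Khand reaction (steps 1–7). Geranyl acetate supplies the ten carbons of C1, its methyl and carboxyl, C4 and the whole side chain (steps 8–11), and two units of 10 are attached while these acids are still unhindered (step 12). The cyclobutane is closed last (step 16); the third unit and phenol release follow (steps 17–19).
4. Stereochemistry: C4 of the bicycle comes from a copper-catalysed asymmetric SN2′ methylation; C4a, C7a, C7 and C6 follow by relay, and C6 is inverted in every esterification. The four cyclobutane centres come from a chiral-at-rhodium photocatalyst (absolute) and from biradical closure (relative). Both alkene geometries come from geraniol and a Knoevenagel–Doebner condensation.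

Key step: step 16

Notation: Inc is the (4R,4aR,6R,7R,7aS)-2,4,7-trimethyloctahydro-1H-cyclopenta[c]pyridin-6-yl group. Cyclobutane locants are C1 (methyl, carboxylate), C2 (aryl), C3 (carboxylate or acyl), C4 (side chain).

Assumption: the ligand enantiomer in step 3 is written as that expected to give the configuration drawn; if the sense of induction proved opposite, the mirror-image ligand would be used. The metal-centred configuration of the catalyst in step 16 is defined as the one that gives 24.

**Route**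

Step 1
Reactants: 1 but-2-yn-1-amine hydrochloride
Product: 2 methyl but-2-yn-1-ylcarbamate
Conditions: ClCO2Me, Et3N, CH2Cl2, 0 °C to rt
Reagents that add atoms: methyl chloroformate, COC(=O)Cl
Why: Schotten–Baumann-type N-acylation gives a carbamate that tolerates the cobalt and copper steps and later becomes the N-methyl group.

Step 2
Reactants: 2 methyl but-2-yn-1-ylcarbamate; 3 (2E)-1,4-dibromobut-2-ene (3 equiv)
Product: 4 methyl [(2E)-4-bromobut-2-en-1-yl](but-2-yn-1-yl)carbamate
Conditions: NaH, DMF, 0 °C; then 3, 0 °C to rt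
Reagents that add atoms: none
Why: SN2 N-alkylation of the carbamate anion at an allylic bromide, with excess dibromide to suppress double substitution.

Step 3
Reactants: 4 methyl [(2E)-4-bromobut-2-en-1-yl](but-2-yn-1-yl)carbamate
Product: 5 methyl but-2-yn-1-yl[(2R)-2-methylbut-3-en-1-yl]carbamate
Conditions: CuBr·SMe2 (5 mol %, monovalent copper), (S,S)-Taniaphos (6 mol %; C43H39FeNP2, a ferrocene diphosphine of divalent iron), MeMgBr, CH2Cl2, −75 °C
Reagents that add atoms: methylmagnesium bromide, C[Mg]Br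
Why: Copper-catalysed asymmetric allylic alkylation should deliver methyl to the γ-carbon (SN2′), the chiral diphosphine on copper choosing the alkene face and so setting the (R) centre that becomes C4 of the bicycle.

Step 4
Reactants: 5 methyl but-2-yn-1-yl[(2R)-2-methylbut-3-en-1-yl]carbamate
Product: 6 methyl (4R,4aR)-4,7-dimethyl-6-oxo-1,3,4,4a,5,6-hexahydro-2H-cyclopenta[c]pyridine-2-carboxylate
Conditions: Co2(CO)8 (10 mol %, zerovalent cobalt), tetramethylthiourea (60 mol %), CO (1 atm), toluene, 70 °C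
Reagents that add atoms: carbon monoxide, [C-]#[O+]
Why: The intramolecular Pauson–Khand [2+2+1] reaction closes the piperidine and the cyclopentenone at once, and C4a should form with H4a cis to the C4 methyl because that methyl stays pseudo-equatorial in the chair-like cyclisation.

Step 5
Reactants: 6 methyl (4R,4aR)-4,7-dimethyl-6-oxo-1,3,4,4a,5,6-hexahydro-2H-cyclopenta[c]pyridine-2-carboxylate
Product: 8 methyl (4R,4aR,7R,7aS)-4,7-dimethyl-6-oxooctahydro-2H-cyclopenta[c]pyridine-2-carboxylate, via C7-epimeric ketone 7 (not isolated)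
Conditions: H2 (4 atm), 10% Pd/C, EtOAc, rt; filter; then K2CO3 (0.3 equiv), MeOH, rt
Reagents that add atoms: none
Why: Heterogeneous hydrogenation should add to C7=C7a from the face of H4a and give the cis ring fusion, after which base equilibrates C7 (α to the ketone) to the more stable methyl trans to C1.

Step 6
Reactants: 8 methyl (4R,4aR,7R,7aS)-4,7-dimethyl-6-oxooctahydro-2H-cyclopenta[c]pyridine-2-carboxylate
Product: 9 methyl (4R,4aR,6S,7R,7aS)-6-hydroxy-4,7-dimethyloctahydro-2H-cyclopenta[c]pyridine-2-carboxylate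
Conditions: LiBH(s-Bu)3 (L-Selectride), THF, −78 °C; then H2O
Reagents that add atoms: none
Why: As with 2-alkylcyclopentanones, the bulky hydride should attack anti to the adjacent C7 methyl and give the (6S) alcohol with OH cis to that methyl.

Step 7
Reactants: 9 methyl (4R,4aR,6S,7R,7aS)-6-hydroxy-4,7-dimethyloctahydro-2H-cyclopenta[c]pyridine-2-carboxylate
Product: 10 (4R,4aR,6S,7R,7aS)-2,4,7-trimethyloctahydro-1H-cyclopenta[c]pyridin-6-ol
Conditions: LiAlH4, THF, reflux; then H2O, aq. NaOH
Reagents that add atoms: none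
Why: Hydride reduction of the methyl carbamate to the N-methyl amine, with no stereocentre touched.

Step 8
Reactants: 11 geranyl acetate
Product: 12 (2E,6E)-8-hydroxy-3,7-dimethylocta-2,6-dien-1-yl acetate
Conditions: SeO2 (10 mol %), t-BuOOH, salicylic acid (10 mol %), CH2Cl2, rt
Reagents that add atoms: tert-butyl hydroperoxide, CC(C)(C)OO; selenium dioxide, O=[Se]=O (catalytic carrier of the oxygen atom)
Why: Allylic oxidation by ene reaction and [2,3]-shift occurs at the (E)-methyl of the electron-richer terminal alkene and keeps the (E) geometry.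

Step 9
Reactants: 12 (2E,6E)-8-hydroxy-3,7-dimethylocta-2,6-dien-1-yl acetate
Product: 13 (2E,6E)-2,6-dimethylocta-2,6-diene-1,8-diol
Conditions: K2CO3 (0.2 equiv), MeOH, rt
Reagents that add atoms: none
Why: Base-catalysed transesterification removes the acetate as methyl acetate.

Step 10
Reactants: 13 (2E,6E)-2,6-dimethylocta-2,6-diene-1,8-diol
Product: 14 (2E,6E)-2,6-dimethylocta-2,6-dienedial
Conditions: activated MnO2 (tetravalent manganese), CH2Cl2, rt
Reagents that add atoms: none
Why: MnO2 oxidises both allylic alcohols to the enals without moving the double bonds.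

Step 11
Reactants: 14 (2E,6E)-2,6-dimethylocta-2,6-dienedial
Product: 15 (2E,6E)-2,6-dimethylocta-2,6-dienedioic acid
Conditions: NaClO2, NaH2PO4, 2-methylbut-2-ene, t-BuOH/H2O, 0 °C to rt
Reagents that add atoms: sodium chlorite, [Na+].[O-]Cl=O
Why: Pinnick oxidation converts both enals to the acids with retention of alkene geometry, the alkene scavenger removing hypochlorous acid.

Step 12
Reactants: 15 (2E,6E)-2,6-dimethylocta-2,6-dienedioic acid; 10 (4R,4aR,6S,7R,7aS)-2,4,7-trimethyloctahydro-1H-cyclopenta[c]pyridin-6-ol (2.2 equiv)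
Product: 16 bis(Inc) (2E,6E)-2,6-dimethylocta-2,6-dienedioate
Conditions: PPh3, DIAD, THF, 0 °C to rt
Reagents that add atoms: none
Why: Double Mitsunobu esterification inverts C6 of each alcohol from (S) to the (R) configuration of the target, and it places the ester on the future quaternary carbon while that acid is still an unhindered enoic acid.

Step 13
Reactants: 17 vanillin
Product: 18 4-(allyloxy)-3-methoxybenzaldehyde
Conditions: allyl bromide, K2CO3, DMF, rt
Reagents that add atoms: allyl bromide, C=CCBr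
Why: Williamson etherification installs a phenol protecting group that can later be removed under neutral conditions.

Step 14
Reactants: 18 4-(allyloxy)-3-methoxybenzaldehyde
Product: 19 (2E)-3-[4-(allyloxy)-3-methoxyphenyl]prop-2-enoic acid
Conditions: malonic acid, pyridine, piperidine (cat.), 100 °C
Reagents that add atoms: malonic acid, OC(=O)CC(=O)O
Why: Knoevenagel–Doebner condensation with decarboxylation gives the (E)-cinnamic acid.

Step 15
Reactants: 19 (2E)-3-[4-(allyloxy)-3-methoxyphenyl]prop-2-enoic acid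
Product: 21 (2E)-3-[4-(allyloxy)-3-methoxyphenyl]-1-(3,5-dimethyl-1H-pyrazol-1-yl)prop-2-en-1-one, via acid chloride 20 (not isolated)
Conditions: (COCl)2, DMF (cat.), CH2Cl2, 0 °C to rt, evaporate; then 3,5-dimethyl-1H-pyrazole, Et3N, CH2Cl2, 0 °C
Reagents that add atoms: 3,5-dimethyl-1H-pyrazole, Cc1cc(C)[nH]n1
Why: N-acylation of the pyrazole through the acid chloride gives a bidentate acyl donor that binds the chiral Lewis acid and is later cleaved like an active amide.

Step 16
Reactants: 21 (2E)-3-[4-(allyloxy)-3-methoxyphenyl]-1-(3,5-dimethyl-1H-pyrazol-1-yl)prop-2-en-1-one; 16 bis(Inc) (2E,6E)-2,6-dimethylocta-2,6-dienedioate (3 equiv, excess recovered)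
Product: 24 Inc (1R,2S,3S,4S)-2-[4-(allyloxy)-3-methoxyphenyl]-3-[(3,5-dimethyl-1H-pyrazol-1-yl)carbonyl]-1-methyl-4-[(3E)-3-methyl-5-oxo-5-(Inc-oxy)pent-3-en-1-yl]cyclobutane-1-carboxylate, via diester bis(tetrafluoroborate) 22 (not isolated), via cycloadduct bis(tetrafluoroborate) 23 (not isolated)
Conditions: 16, HBF4·OEt2 (2 equiv per 16), acetone, 0 °C; [Rh(C17H16NS)2(NCMe)2]PF6 (4 mol %, enantiomer chosen for the (1R,2S,3S,4S) cyclobutane; trivalent rhodium; C17H16NS = cyclometalated 5-tert-butyl-2-phenyl-1,3-benzothiazole), 21 added by syringe pump, blue LEDs (450 nm), degassed, rt; then aq. NaHCO3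
Reagents that add atoms: none
Why: Proposed new method: the N-acylpyrazole of 21 chelates the chiral-at-metal rhodium Lewis acid through N2 and the carbonyl oxygen, and only this bound complex absorbs blue light and relaxes to a triplet 1,2-biradical on the cinnamoyl C=C; the closest known reaction types are the visible-light [2+2] photocycloaddition of rhodium-bound α,β-unsaturated N-acyl azoles with styrenes and dienes and the sensitised crossed [2+2] photocycloaddition of aryl-conjugated enone-type triplets with acrylates, here extended to a trisubstituted 2-methylalk-2-enoate. The α-carbon (C3) should add to the only monosubstituted β-carbon of 22 (C4; the other enoate terminus is β,β-disubstituted and stays untouched), giving the most stabilised triplet 1,4-biradical (4-alkoxybenzylic at C2, tertiary α-ester at C1), and after intersystem crossing the cyclobutane closes stepwise by radical–radical bond formation between C1 and C2, so the two carbonyl groups end up 1,3. C3 is set by the rhodium stereocentre, whose tert-butylbenzothiazole ligand shields one face of the bound enone; C4 and C2 follow from C3 because the first bond forms reversibly and only the biradical that can place aryl, acyl and side chain all trans closes productively; C1 is set by allylic 1,3-strain in the planar ester-conjugated radical, which keeps the C4 chain on the side of the methyl group as in the (E)-alkene. The step needs crossed over homo-cycloaddition, secured by slow addition of 21 into an excess of the diester, and the tertiary amines are held as ammonium tetrafluoroborates so that they neither bind rhodium nor quench the excited complex by electron transfer.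

Step 17
Reactants: 24 the N-acylpyrazole cycloadduct
Product: 25 1-Inc 3-hydrogen (1R,2S,3S,4S)-2-[4-(allyloxy)-3-methoxyphenyl]-1-methyl-4-[(3E)-3-methyl-5-oxo-5-(Inc-oxy)pent-3-en-1-yl]cyclobutane-1,3-dicarboxylate
Conditions: LiOH·H2O (1.2 equiv), THF/H2O, 0 °C; then AcOH (1.2 equiv)
Reagents that add atoms: lithium hydroxide, [Li+].[OH-]
Why: The N-acylpyrazole is an activated amide and should hydrolyse much faster than the two hindered secondary alkyl esters, and C3 already has the thermodynamically preferred trans configuration, so any enolisation is harmless.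

Step 18
Reactants: 25 the cyclobutane mono-acid; 10 (4R,4aR,6S,7R,7aS)-2,4,7-trimethyloctahydro-1H-cyclopenta[c]pyridin-6-ol (1.5 equiv)
Product: 26 bis(Inc) (1R,2S,3S,4S)-2-[4-(allyloxy)-3-methoxyphenyl]-1-methyl-4-[(3E)-3-methyl-5-oxo-5-(Inc-oxy)pent-3-en-1-yl]cyclobutane-1,3-dicarboxylate
Conditions: PPh3, DIAD, THF, 0 °C to rt
Reagents that add atoms: none
Why: Mitsunobu esterification of the secondary cyclobutane acid inverts C6 of the third alcohol to the (R) ester, while the ring stereocentres are not involved.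

Step 19
Reactants: 26 the O-allyl tris-ester
Product: 27 bis(Inc) (1R,2S,3S,4S)-2-(4-hydroxy-3-methoxyphenyl)-1-methyl-4-[(3E)-3-methyl-5-oxo-5-(Inc-oxy)pent-3-en-1-yl]cyclobutane-1,3-dicarboxylate (CNP0251577.2)
Conditions: Pd(PPh3)4 (5 mol %, zerovalent palladium), morpholine, THF, rt
Reagents that add atoms: none
Why: Tsuji–Trost deallylation through a π-allyl palladium complex frees the phenol under near-neutral conditions, which avoids base-induced opening of the 4-hydroxyphenyl cyclobutane flanked by two esters and leaves the esters, amines and enoate untouched.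

**Compound list**

1 | but-2-yn-1-amine hydrochloride | CC#CCN.Cl | starting material
2 | methyl but-2-yn-1-ylcarbamate | COC(=O)NCC#CC | intermediate
3 | (2E)-1,4-dibromobut-2-ene | BrC/C=C/CBr | starting material
4 | methyl [(2E)-4-bromobut-2-en-1-yl](but-2-yn-1-yl)carbamate | COC(=O)N(CC#CC)C/C=C/CBr | intermediate
5 | methyl but-2-yn-1-yl[(2R)-2-methylbut-3-en-1-yl]carbamate | COC(=O)N(CC#CC)C[C@@H](C=C)C | intermediate
6 | methyl (4R,4aR)-4,7-dimethyl-6-oxo-1,3,4,4a,5,6-hexahydro-2H-cyclopenta[c]pyridine-2-carboxylate | O=C1C[C@H]2C(CN(C(=O)OC)C[C@@H]2C)=C1C | intermediate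
7 | methyl (4R,4aR,7S,7aS)-4,7-dimethyl-6-oxooctahydro-2H-cyclopenta[c]pyridine-2-carboxylate (cis-fused, C7 methyl cis to C1) | O=C1C[C@H]2[C@H](CN(C(=O)OC)C[C@@H]2C)[C@@H]1C | intermediate
8 | methyl (4R,4aR,7R,7aS)-4,7-dimethyl-6-oxooctahydro-2H-cyclopenta[c]pyridine-2-carboxylate (cis-fused, C7 methyl trans to C1) | O=C1C[C@H]2[C@H](CN(C(=O)OC)C[C@@H]2C)[C@H]1C | intermediate
9 | methyl (4R,4aR,6S,7R,7aS)-6-hydroxy-4,7-dimethyloctahydro-2H-cyclopenta[c]pyridine-2-carboxylate | O[C@H]1C[C@H]2[C@H](CN(C(=O)OC)C[C@@H]2C)[C@H]1C | intermediate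
10 | (4R,4aR,6S,7R,7aS)-2,4,7-trimethyloctahydro-1H-cyclopenta[c]pyridin-6-ol (C6 epimer of Inc–OH) | O[C@H]1C[C@H]2[C@H](CN(C)C[C@@H]2C)[C@H]1C | intermediate
11 | geranyl acetate, (2E)-3,7-dimethylocta-2,6-dien-1-yl acetate | CC(C)=CCC/C(C)=C/COC(C)=O | starting material
12 | (2E,6E)-8-hydroxy-3,7-dimethylocta-2,6-dien-1-yl acetate | OC/C(C)=C/CC/C(C)=C/COC(C)=O | intermediate
13 | (2E,6E)-2,6-dimethylocta-2,6-diene-1,8-diol | OC/C(C)=C/CC/C(C)=C/CO | intermediate
14 | (2E,6E)-2,6-dimethylocta-2,6-dienedial | O=C/C(C)=C/CC/C(C)=C/C=O | intermediate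
15 | (2E,6E)-2,6-dimethylocta-2,6-dienedioic acid | OC(=O)/C(C)=C/CC/C(C)=C/C(=O)O | intermediate
16 | bis(Inc) (2E,6E)-2,6-dimethylocta-2,6-dienedioate | O=C(O[C@@H]1C[C@H]2[C@H](CN(C)C[C@@H]2C)[C@H]1C)/C(C)=C/CC/C(C)=C/C(=O)O[C@@H]1C[C@H]2[C@H](CN(C)C[C@@H]2C)[C@H]1C | intermediate
17 | vanillin | COc1cc(C=O)ccc1O | starting material
18 | 4-(allyloxy)-3-methoxybenzaldehyde | C=CCOc1ccc(C=O)cc1OC | intermediate
19 | (2E)-3-[4-(allyloxy)-3-methoxyphenyl]prop-2-enoic acid | C=CCOc1ccc(/C=C/C(=O)O)cc1OC | intermediate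
20 | (2E)-3-[4-(allyloxy)-3-methoxyphenyl]prop-2-enoyl chloride | C=CCOc1ccc(/C=C/C(=O)Cl)cc1OC | intermediate
21 | (2E)-3-[4-(allyloxy)-3-methoxyphenyl]-1-(3,5-dimethyl-1H-pyrazol-1-yl)prop-2-en-1-one | C=CCOc1ccc(/C=C/C(=O)n2nc(C)cc2C)cc1OC | intermediate
22 | bis(hydrotetrafluoroborate) of 16 (both ring nitrogens protonated) | O=C(O[C@@H]1C[C@H]2[C@H](C[NH+](C)C[C@@H]2C)[C@H]1C)/C(C)=C/CC/C(C)=C/C(=O)O[C@@H]1C[C@H]2[C@H](C[NH+](C)C[C@@H]2C)[C@H]1C.F[B-](F)(F)F.F[B-](F)(F)F | intermediate
23 | bis(hydrotetrafluoroborate) of 24 | COc1cc([C@@H]2[C@@H](C(=O)n3nc(C)cc3C)[C@H](CC/C(C)=C/C(=O)O[C@@H]3C[C@H]4[C@H](C[NH+](C)C[C@@H]4C)[C@H]3C)[C@@]2(C)C(=O)O[C@@H]2C[C@H]3[C@H](C[NH+](C)C[C@@H]3C)[C@H]2C)ccc1OCC=C.F[B-](F)(F)F.F[B-](F)(F)F | intermediate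
24 | Inc (1R,2S,3S,4S)-2-[4-(allyloxy)-3-methoxyphenyl]-3-[(3,5-dimethyl-1H-pyrazol-1-yl)carbonyl]-1-methyl-4-[(3E)-3-methyl-5-oxo-5-(Inc-oxy)pent-3-en-1-yl]cyclobutane-1-carboxylate | COc1cc([C@@H]2[C@@H](C(=O)n3nc(C)cc3C)[C@H](CC/C(C)=C/C(=O)O[C@@H]3C[C@H]4[C@H](CN(C)C[C@@H]4C)[C@H]3C)[C@@]2(C)C(=O)O[C@@H]2C[C@H]3[C@H](CN(C)C[C@@H]3C)[C@H]2C)ccc1OCC=C | intermediate
25 | 1-Inc 3-hydrogen (1R,2S,3S,4S)-2-[4-(allyloxy)-3-methoxyphenyl]-1-methyl-4-[(3E)-3-methyl-5-oxo-5-(Inc-oxy)pent-3-en-1-yl]cyclobutane-1,3-dicarboxylate | COc1cc([C@@H]2[C@@H](C(=O)O)[C@H](CC/C(C)=C/C(=O)O[C@@H]3C[C@H]4[C@H](CN(C)C[C@@H]4C)[C@H]3C)[C@@]2(C)C(=O)O[C@@H]2C[C@H]3[C@H](CN(C)C[C@@H]3C)[C@H]2C)ccc1OCC=C | intermediate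
26 | bis(Inc) (1R,2S,3S,4S)-2-[4-(allyloxy)-3-methoxyphenyl]-1-methyl-4-[(3E)-3-methyl-5-oxo-5-(Inc-oxy)pent-3-en-1-yl]cyclobutane-1,3-dicarboxylate | COc1cc([C@@H]2[C@@H](C(=O)O[C@@H]3C[C@H]4[C@H](CN(C)C[C@@H]4C)[C@H]3C)[C@H](CC/C(C)=C/C(=O)O[C@@H]3C[C@H]4[C@H](CN(C)C[C@@H]4C)[C@H]3C)[C@@]2(C)C(=O)O[C@@H]2C[C@H]3[C@H](CN(C)C[C@@H]3C)[C@H]2C)ccc1OCC=C | intermediate
27 | bis(Inc) (1R,2S,3S,4S)-2-(4-hydroxy-3-methoxyphenyl)-1-methyl-4-[(3E)-3-methyl-5-oxo-5-(Inc-oxy)pent-3-en-1-yl]cyclobutane-1,3-dicarboxylate | COc1cc([C@@H]2[C@@H](C(=O)O[C@@H]3C[C@H]4[C@H](CN(C)C[C@@H]4C)[C@H]3C)[C@H](CC/C(C)=C/C(=O)O[C@@H]3C[C@H]4[C@H](CN(C)C[C@@H]4C)[C@H]3C)[C@@]2(C)C(=O)O[C@@H]2C[C@H]3[C@H](CN(C)C[C@@H]3C)[C@H]2C)ccc1O | target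

**Step count and risks**

Total step count: 19. Longest linear sequence: 12 steps (1–7, 12, 16–19).

Steps most likely to fail:

1. Step 16 (proposed new method). The bound triplet may decay by E/Z isomerisation or add to a second molecule of 21 faster than to the hindered, electron-poor enoate. First bond formation at the benzylic carbon would give the head-to-head ring, and the ammonium salts may slow catalyst turnover.
 Fallback: a racemic, sensitised cycloaddition on simple esters with the configuration secured afterwards by the enantiopure alcohol. It sets out from 19 and 15 and comes back at 26, using only known reaction types: triplet sensitisation of a cinnamate ester and capture by an alkene (as known for aryl-conjugated enone triplets with acrylates), saponification and Mitsunobu esterification. Acid 19 is methylated (MeI, K2CO3, DMF) to methyl (2E)-3-[4-(allyloxy)-3-methoxyphenyl]prop-2-enoate F1, and diacid 15 is esterified (MeOH, cat. H2SO4) to dimethyl (2E,6E)-2,6-dimethylocta-2,6-dienedioate F2. F1 is irradiated at 405 nm with thioxanthen-9-one in neat, degassed F2 (large excess, recovered), with no amine and no catalyst-bound substrate present. This should give the racemic all-trans adduct dimethyl rac-(1R,2S,3S,4S)-2-[4-(allyloxy)-3-methoxyphenyl]-4-[(3E)-5-methoxy-3-methyl-5-oxopent-3-en-1-yl]-1-methylcyclobutane-1,3-dicarboxylate F3. Saponification (KOH, MeOH/H2O, heat) gives rac-(1R,2S,3S,4S)-2-[4-(allyloxy)-3-methoxyphenyl]-4-[(3E)-4-carboxy-3-methylbut-3-en-1-yl]-1-methylcyclobutane-1,3-dicarboxylic acid F4. A threefold Mitsunobu esterification with 10 (PPh3, DIAD) then gives 26 together with its diastereomer built on the mirror-image ring, bis(Inc) (1S,2R,3R,4R)-2-[4-(allyloxy)-3-methoxyphenyl]-1-methyl-4-[(3E)-3-methyl-5-oxo-5-(Inc-oxy)pent-3-en-1-yl]cyclobutane-1,3-dicarboxylate F5. The two are separated by chromatography and 26 goes on to step 19. This fallback removes the catalyst and amine problems and raises the partner concentration, but it does not correct a wrong regiochemistry.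

2. Step 18. Displacement at the hindered C6 oxyphosphonium by the zwitterionic amino acid may be slow, so that elimination of the activated alcohol takes over.
 Fallback: retentive acyl transfer in place of inversion, setting out from 10 and 24 and coming back at 26. Alcohol 10 is inverted once by a Mitsunobu reaction with 4-nitrobenzoic acid (PPh3, DIAD) to Inc 4-nitrobenzoate F6. Methanolysis (K2CO3, MeOH) gives the (6R) alcohol (4R,4aR,6R,7R,7aS)-2,4,7-trimethyloctahydro-1H-cyclopenta[c]pyridin-6-ol F7. Its sodium alkoxide (NaN(SiMe3)2, THF, −40 °C to rt) is acylated directly by the N-acylpyrazole 24 with retention at C6, the pyrazolide acting as leaving group. This gives 26 and makes step 17 unnecessary.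

3. Step 3. Regiocontrol (SN2 against SN2′) or enantioselectivity may be lost in the copper-catalysed methylation, and this is the step that fixes the absolute configuration of all three amino alcohol units.
 Fallback: chiral pool in place of asymmetric catalysis, setting out from 2 and coming back at 5. The sodium salt of 2 (NaH, DMF) is alkylated with (R)-(3-bromo-2-methylpropoxy)(tert-butyl)dimethylsilane, the silyl ether of the commercial bromo alcohol, to methyl but-2-yn-1-yl[(2S)-3-{[tert-butyl(dimethyl)silyl]oxy}-2-methylpropyl]carbamate F8. Bu4NF in THF gives methyl but-2-yn-1-yl[(2S)-3-hydroxy-2-methylpropyl]carbamate F9. Dess–Martin oxidation gives methyl but-2-yn-1-yl[(2S)-2-methyl-3-oxopropyl]carbamate F10, which is methylenated at once by a Wittig reaction (Ph3P=CH2, THF, −78 °C) to 5.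

Further compounds

F1 | step 16 | methyl (2E)-3-[4-(allyloxy)-3-methoxyphenyl]prop-2-enoate | C=CCOc1ccc(/C=C/C(=O)OC)cc1OC
F2 | step 16 | dimethyl (2E,6E)-2,6-dimethylocta-2,6-dienedioate | COC(=O)/C(C)=C/CC/C(C)=C/C(=O)OC
F3 | step 16 | dimethyl rac-(1R,2S,3S,4S)-2-[4-(allyloxy)-3-methoxyphenyl]-4-[(3E)-5-methoxy-3-methyl-5-oxopent-3-en-1-yl]-1-methylcyclobutane-1,3-dicarboxylate (racemate, one enantiomer drawn) | COc1cc([C@@H]2[C@@H](C(=O)OC)[C@H](CC/C(C)=C/C(=O)OC)[C@@]2(C)C(=O)OC)ccc1OCC=C
F4 | step 16 | rac-(1R,2S,3S,4S)-2-[4-(allyloxy)-3-methoxyphenyl]-4-[(3E)-4-carboxy-3-methylbut-3-en-1-yl]-1-methylcyclobutane-1,3-dicarboxylic acid (racemate, one enantiomer drawn) | COc1cc([C@@H]2[C@@H](C(=O)O)[C@H](CC/C(C)=C/C(=O)O)[C@@]2(C)C(=O)O)ccc1OCC=C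
F5 | step 16 | bis(Inc) (1S,2R,3R,4R)-2-[4-(allyloxy)-3-methoxyphenyl]-1-methyl-4-[(3E)-3-methyl-5-oxo-5-(Inc-oxy)pent-3-en-1-yl]cyclobutane-1,3-dicarboxylate | COc1cc([C@H]2[C@H](C(=O)O[C@@H]3C[C@H]4[C@H](CN(C)C[C@@H]4C)[C@H]3C)[C@@H](CC/C(C)=C/C(=O)O[C@@H]3C[C@H]4[C@H](CN(C)C[C@@H]4C)[C@H]3C)[C@]2(C)C(=O)O[C@@H]2C[C@H]3[C@H](CN(C)C[C@@H]3C)[C@H]2C)ccc1OCC=C
F6 | step 18 | (4R,4aR,6R,7R,7aS)-2,4,7-trimethyloctahydro-1H-cyclopenta[c]pyridin-6-yl 4-nitrobenzoate | O=C(O[C@@H]1C[C@H]2[C@H](CN(C)C[C@@H]2C)[C@H]1C)c1ccc(cc1)[N+](=O)[O-]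
F7 | step 18 | (4R,4aR,6R,7R,7aS)-2,4,7-trimethyloctahydro-1H-cyclopenta[c]pyridin-6-ol | O[C@@H]1C[C@H]2[C@H](CN(C)C[C@@H]2C)[C@H]1C
F8 | step 3 | methyl but-2-yn-1-yl[(2S)-3-{[tert-butyl(dimethyl)silyl]oxy}-2-methylpropyl]carbamate | COC(=O)N(CC#CC)C[C@@H](CO[Si](C)(C)C(C)(C)C)C
F9 | step 3 | methyl but-2-yn-1-yl[(2S)-3-hydroxy-2-methylpropyl]carbamate | COC(=O)N(CC#CC)C[C@@H](CO)C
F10 | step 3 | methyl but-2-yn-1-yl[(2S)-2-methyl-3-oxopropyl]carbamate | COC(=O)N(CC#CC)C[C@@H](C=O)C
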